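## Analysis of the target

Morusyunnansin E (24) is a flavan: a chroman (benzo ring A fused to dihydropyran ring C) carrying a 2,4-dihydroxyphenyl group (ring B) at C2, a methoxy group at C7 and an (E)-4-hydroxy-3-methylbut-2-enyl chain at C8. C2 is the only stereocentre and is (S). The only other stereochemical element is the E geometry of the side-chain alkene, which is too remote to interact with C2. C3 and C4 are plain methylene groups, so C2 has no neighbouring functional group through which asymmetric induction could be relayed. The C2–O1 bond is the weak point: it is benzylic to a ring with ortho and para oxygens, so acid can ionise it, and base can open it through a quinone methide once the ring B phenols are free. Either process racemises C2. The primary allylic alcohol, the trisubstituted alkene and the resorcinol ring rule out hydrogenation, strong acid and strong oxidants late in the route. Ring A is contiguously tetrasubstituted (C4a, C8a, C8, C7) and needs regiospecific arene chemistry. The strategy rests on the C2–H bond: it is alpha to O1 and benzylic to ring B, hence a good hydride donor, and in an open precursor whose C4 is the electrophilic carbon of an alkylidene malonate on C4a it lies 1,5 to C4.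

## Retrosynthetic reasoning

**Protecting groups.** Target 24 is traced back to its tris-silyl ether 23. Silyl ethers on ring B keep that ring electron-rich, which the hydride donor needs. A silyl ether on the allylic alcohol is inert to zerovalent palladium, which an allylic ester would not be. All three fall in one fluoride step.

**Functional group addition at C3.** C3 of 23 is unfunctionalised, but closing ring C through C2–C3 needs a carbon nucleophile at C3. A geminal diester is therefore added in the retrosynthetic direction: 23 comes from monoacid 21, this from diacid 20, and this from diallyl ester 19. Allyl esters are chosen because they can be cleaved under neutral conditions. The first carboxyl then leaves thermally and the second by a radical chain. No C3 carbanion is formed at any point, so O1 cannot be expelled as a phenoxide by beta-elimination.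

**Key disconnection.** In 19 the C2–C3 bond is cut and one hydrogen is moved from C4 back to C2. This gives benzylidene malonate 18, an achiral, open isomer of 19. The cut is made here because it removes ring C and the stereocentre together and leaves only an aryl benzyl ether and an alkylidene malonate. Forward, a chiral Sc(OTf)3 complex must trigger the 1,5-hydride transfer and control the ring closure at C2.

**C3=C4.** Compound 18 is cut at the alkylidene double bond into aldehyde 16 and diallyl malonate 17 (Knoevenagel condensation). The phenol must already be alkylated at this point, since a free salicylaldehyde would lactonise to a coumarin.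

**O1–CH2 (the future O1–C2 bond).** Aldehyde 16 is cut at the ether oxygen into salicylaldehyde 12 and benzyl alcohol 15, joined forward by a redox dehydration under neutral conditions. This avoids both a phenoxide in a polar solvent, which would strip aryl silyl ethers, and a labile benzylic halide. Alcohol 15 comes from 2,4-dihydroxybenzaldehyde 13 through bis-silyl ether 14.

**C4–C4a.** The formyl carbon of 12 is removed to give phenol 10. Forward, a magnesium-mediated formylation (through salicyl alcohol 11) goes only ortho to the free hydroxyl, and only one such position is open.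

**O–CH3 and C8–side chain.** Phenol 10 comes from the symmetrical dimethyl ether 9 by cleavage of one methyl group. Compound 9 is cut between ring carbon and side-chain CH2 into 1,3-dimethoxybenzene 7 (through its 2-lithio derivative 8) and allylic bromide 6. The position between the two methoxy groups is the only doubly activated one, so the 1,2,3-pattern is unambiguous, and SN2 alkylation leaves the alkene geometry untouched.

**Side chain.** Bromide 6 is traced through alcohol 5 and silyl ether 4 to hydroxy acetate 3, and this to prenyl acetate 1 (with enal 2 as over-oxidation product). Allylic oxidation of the methyl group trans to the chain sets the E geometry at the outset; the remaining steps only exchange the functions at the two ends.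

## Alternatives that were turned down

**Alternative 1:** Ring A is disconnected into a vinylketene and an alkoxyalkyne, and ring C is closed later through O1–C2.
- Forward: irradiation of diazo enone A1 gives a vinylketene by Wolff rearrangement. It adds methoxyalkyne A2 in a [2+2] cycloaddition; the cyclobutenone opens (4π), recloses (6π) and tautomerises to phenol A3. New bonds are C8a–C8, C6–C7 and C4a–C8a. After removal of the triethylsilyl group, the phenol would displace the activated (R)-carbinol with inversion.
- For it: the ynol ether polarity fixes the full substitution pattern of ring A. The carbinol stereocentre can be set beforehand by a well-established asymmetric ketone reduction. On certainty of absolute configuration it is stronger than the chosen route, whose asymmetric step is new.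
- Against it: A1 and A2 each need several steps, and A2 is a sensitive skipped enyne ynol ether. The ketene can also add to the trisubstituted alkene. Ring C closure is a substitution at a 2,4-dioxygenated benzylic carbinol, which tends to ionise and lose enantiopurity. The step count is roughly double, for a ring that can be bought as an arene.
- Comparison: the chosen route buys ring A, dresses it by ortho-metalation, and creates C2 in a ring closure that needs no leaving group at that carbon.

**Alternative 2:** C2–C3 and O1–C8a are disconnected with ring A at the cyclohexadiene oxidation level.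
- Forward: bis(silyloxy)diene A4 adds through its terminal carbon to aldehyde 14 under a Ti(Oi-Pr)4/BINOL catalyst (vinylogous Mukaiyama aldol). The aldol hydroxyl condenses onto the C8a carbonyl to give dihydropyranone A5. Reduction of the C4 carbonyl and loss of water would then aromatise ring A and leave C4 as a methylene group.
- For it: enantioselective aldol additions of such dienes to aromatic aldehydes are an established reaction type, so its stereo-defining step has closer precedent than the chosen one. It uses the same aldehyde 14, and C4 ends at the right oxidation level.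
- Against it: the cyclohexenone behind A4 needs C-alkylation of a cyclic 1,3-dione and a regiodefined enol ether at C7, both prone to isomer mixtures. Aldehyde 14 is deactivated and ortho-hindered. A5 can racemise by retro-oxa-Michael opening. The aromatisation needs acid and passes through a cation next to the ionisable C2–O1 bond and the allylic silyl ether.
- Comparison: the chosen route keeps ring A aromatic throughout and never exposes C2 to acid after it is formed.

**Alternative 3:** O1–C2 and C3–C4 are disconnected in one cycloaddition.
- Forward: dehydration of salicyl alcohol A6 (the same substance as 11) gives an ortho-quinone methide. It reacts as a heterodiene with styrene A7 in an inverse-demand [4+2] cycloaddition and gives A8, identical with 23.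
- For it: it is the shortest approach, needs no temporary groups, and its regiochemistry follows from polarity. In step economy it is clearly stronger: it reaches 23 without the three steps the chosen route spends on removing the diester.
- Against it: the quinone methide is unsubstituted at its methylene carbon and offers a chiral acid only one oxygen to bind. Styrene A7 has no hydrogen-bond donor or chelating group. A thermal background reaction and oligomerisation of the quinone methide compete. The acid that generates the quinone methide also ionises C2–O1 of the product.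
- Comparison: the chosen route pays three extra steps for a malonate that gives a chiral Lewis acid a two-point binding site directly at the reacting carbons.

Key step: step 12

Assumption: the sense of induction of the N,N'-dioxide–Sc(OTf)3 catalyst on this substrate class cannot be predicted; the ligand enantiomer (both are accessible from L- or D-pipecolic acid) that delivers (2R)-19 is taken as chosen after a trial run.

Remark: (2R) in 19 and 20 and (2S) in 21 to 24 denote the same spatial arrangement; the descriptor changes only because the C3 diester outranks the aryl group.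

## Route

Step 1
Reactants: 1 prenyl acetate (3-methylbut-2-enyl acetate)
Product: 3 (E)-4-hydroxy-3-methylbut-2-enyl acetate, via (E)-4-acetoxy-2-methylbut-2-enal 2 (not isolated)
Conditions: SeO2 (cat.), t-BuOOH, CH2Cl2, rt; then NaBH4, MeOH, 0 °C
Reagents that add atoms: tert-butyl hydroperoxide, CC(C)(C)OO (the hydroxyl oxygen, passed on through SeO2, O=[Se]=O)
Why: Allylic oxidation by SeO2 (ene reaction, then [2,3]-sigmatropic shift) attacks the methyl group trans to the chain, which fixes the E geometry; the portion oxidised further to enal 2 is returned to 3 by borohydride in the same flask.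

Step 2
Reactants: 3 (E)-4-hydroxy-3-methylbut-2-enyl acetate
Product: 4 (E)-4-(tert-butyldimethylsilyloxy)-3-methylbut-2-enyl acetate
Conditions: TBSCl, imidazole, CH2Cl2, 0 °C to rt
Reagents that add atoms: tert-butyldimethylsilyl chloride, CC(C)(C)[Si](C)(C)Cl
Why: Routine silylation of a primary alcohol.

Step 3
Reactants: 4 (E)-4-(tert-butyldimethylsilyloxy)-3-methylbut-2-enyl acetate
Product: 5 (E)-4-(tert-butyldimethylsilyloxy)-3-methylbut-2-en-1-ol
Conditions: K2CO3 (cat.), MeOH, 0 °C
Reagents that add atoms: none
Why: Methanolysis (transesterification) of the acetate; an alkyl silyl ether is stable to carbonate in methanol.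

Step 4
Reactants: 5 (E)-4-(tert-butyldimethylsilyloxy)-3-methylbut-2-en-1-ol
Product: 6 tert-butyl{[(E)-4-bromo-2-methylbut-2-enyl]oxy}dimethylsilane
Conditions: CBr4, PPh3, CH2Cl2, 0 °C
Reagents that add atoms: carbon tetrabromide, BrC(Br)(Br)Br
Why: Appel bromination; displacement at the primary allylic carbon under neutral conditions should proceed without allylic transposition or loss of the E geometry, and the bromide is used at once.

Step 5
Reactants: 7 1,3-dimethoxybenzene; 6 tert-butyl{[(E)-4-bromo-2-methylbut-2-enyl]oxy}dimethylsilane
Product: 9 2-[(E)-4-(tert-butyldimethylsilyloxy)-3-methylbut-2-enyl]-1,3-dimethoxybenzene, via 2,6-dimethoxyphenyllithium 8 (not isolated)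
Conditions: n-BuLi, THF, 0 °C to rt; then 6, −78 °C to rt
Reagents that add atoms: none
Why: Directed ortho-metalation at the only position flanked by both methoxy groups, then SN2 alkylation of the aryllithium at the primary allylic bromide, which leaves the alkene geometry untouched.

Step 6
Reactants: 9 2-[(E)-4-(tert-butyldimethylsilyloxy)-3-methylbut-2-enyl]-1,3-dimethoxybenzene
Product: 10 2-[(E)-4-(tert-butyldimethylsilyloxy)-3-methylbut-2-enyl]-3-methoxyphenol
Conditions: NaSEt, DMF, 120 °C; aqueous NH4Cl
Reagents that add atoms: none
Why: SN2 demethylation of an aryl methyl ether by thiolate; it should stop after one methyl group because the phenoxide formed is a poor leaving group for the second, the two methoxy groups are equivalent, and a soft thiolate should not attack silicon of an alkyl silyl ether.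

Step 7
Reactants: 10 2-[(E)-4-(tert-butyldimethylsilyloxy)-3-methylbut-2-enyl]-3-methoxyphenol
Product: 12 3-[(E)-4-(tert-butyldimethylsilyloxy)-3-methylbut-2-enyl]-2-hydroxy-4-methoxybenzaldehyde, via salicyl alcohol 11 (not isolated)
Conditions: MgCl2, Et3N, (CH2O)n, MeCN, 80 °C
Reagents that add atoms: paraformaldehyde (as formaldehyde), C=O
Why: Magnesium-mediated ortho-formylation (Casnati–Skattebøl); the magnesium phenoxide delivers formaldehyde to the single free ortho position, and the alkoxide of 11 is oxidised by hydride transfer to a second formaldehyde.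

Step 8
Reactants: 13 2,4-dihydroxybenzaldehyde
Product: 14 2,4-bis(tert-butyldimethylsilyloxy)benzaldehyde
Conditions: TBSCl, imidazole, DMF, rt
Reagents that add atoms: tert-butyldimethylsilyl chloride, CC(C)(C)[Si](C)(C)Cl
Why: Silylation of both phenols; excess reagent also covers the hydrogen-bonded ortho hydroxyl.

Step 9
Reactants: 14 2,4-bis(tert-butyldimethylsilyloxy)benzaldehyde
Product: 15 [2,4-bis(tert-butyldimethylsilyloxy)phenyl]methanol
Conditions: NaBH4, THF/MeOH, −10 °C
Reagents that add atoms: none
Why: Borohydride reduction of the aldehyde; low temperature and the protic medium should keep the alkoxide from pulling the ortho silyl group onto the benzylic oxygen.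

Step 10
Reactants: 12 3-[(E)-4-(tert-butyldimethylsilyloxy)-3-methylbut-2-enyl]-2-hydroxy-4-methoxybenzaldehyde; 15 [2,4-bis(tert-butyldimethylsilyloxy)phenyl]methanol
Product: 16 2-{[2,4-bis(tert-butyldimethylsilyloxy)phenyl]methoxy}-3-[(E)-4-(tert-butyldimethylsilyloxy)-3-methylbut-2-enyl]-4-methoxybenzaldehyde
Conditions: PPh3, DIAD, THF, 0 °C to rt
Reagents that add atoms: none
Why: Mitsunobu etherification; the chelated salicylaldehyde hydroxyl is acidic enough to serve as pronucleophile, the alcohol is primary, and the neutral medium should spare the aryl silyl ethers.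

Step 11
Reactants: 16 2-{[2,4-bis(tert-butyldimethylsilyloxy)phenyl]methoxy}-3-[(E)-4-(tert-butyldimethylsilyloxy)-3-methylbut-2-enyl]-4-methoxybenzaldehyde; 17 diallyl malonate
Product: 18 diallyl 2-({2-{[2,4-bis(tert-butyldimethylsilyloxy)phenyl]methoxy}-3-[(E)-4-(tert-butyldimethylsilyloxy)-3-methylbut-2-enyl]-4-methoxyphenyl}methylidene)propanedioate
Conditions: piperidine (cat.), AcOH (cat.), toluene, 4 Å MS, 80 °C
Reagents that add atoms: none
Why: Knoevenagel condensation; the phenol is already alkylated, so no coumarin can form, and without a Lewis acid the hydride shift should not start at this temperature.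

Step 12
Reactants: 18 diallyl 2-({2-{[2,4-bis(tert-butyldimethylsilyloxy)phenyl]methoxy}-3-[(E)-4-(tert-butyldimethylsilyloxy)-3-methylbut-2-enyl]-4-methoxyphenyl}methylidene)propanedioate
Product: 19 diallyl (2R)-2-[2,4-bis(tert-butyldimethylsilyloxy)phenyl]-8-[(E)-4-(tert-butyldimethylsilyloxy)-3-methylbut-2-enyl]-7-methoxychroman-3,3-dicarboxylate
Conditions: Sc(OTf)3 (10 mol%), chiral N,N'-dioxide ligand (from pipecolic acid, 2,6-diisopropylanilide arms, 11 mol%), 4 Å MS, ClCH2CH2Cl, 35 °C
Reagents that add atoms: none
Why: Proposed new method: the chiral N,N'-dioxide–Sc(OTf)3 complex chelates the two ester carbonyls of 18 and raises the electrophilicity of the benzylidene carbon (future C4), which accepts a hydride through space from the O–CH2 group 1,5 to it, leaving an aryl-stabilised oxocarbenium ion (O1=C2) paired with a scandium-bound malonate enolate. The enolate carbon (C3) then adds to C2 and closes ring C in a 6-endo-trig mode with respect to the O1=C2 bond (enolexo with respect to the enolate). The closest known reaction type is the Lewis-acid-catalysed 1,5-hydride shift and cyclisation of ortho-benzyloxy and ortho-dialkylamino benzylidene malonates, which has chiral-catalyst versions only in the amine series; carrying it over to a benzyl ether under chiral Lewis acid control is the new element. C2 is the only new stereocentre and is set by the catalyst: the ligand sphere around scandium selects one of the two enantiotopic O–CH2 hydrogens and shields one face of the planar oxocarbenium ion while the enolate is still bound, so that bond formation within the ion pair should outrun bond rotation. The step needs site selectivity, which the substrate secures because the O–CH2–Ar hydrogens are the only hydridic C–H bonds 1,5 to the acceptor and are activated by both O1 and the 2,4-bis(silyloxy)phenyl ring, while the C8 side chain next to O1 buttresses the benzyloxy group towards the alkylidene carbon. It also needs the Lewis acid to activate the acceptor, which the C7 methoxy group deactivates, without ionising the benzyl ether; two-point chelation by the geminal diester directs the metal to the malonate.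

Step 13
Reactants: 19 diallyl (2R)-2-[2,4-bis(tert-butyldimethylsilyloxy)phenyl]-8-[(E)-4-(tert-butyldimethylsilyloxy)-3-methylbut-2-enyl]-7-methoxychroman-3,3-dicarboxylate
Product: 21 (2S,3RS)-2-[2,4-bis(tert-butyldimethylsilyloxy)phenyl]-8-[(E)-4-(tert-butyldimethylsilyloxy)-3-methylbut-2-enyl]-7-methoxychroman-3-carboxylic acid, via chroman-3,3-dicarboxylic acid 20 (not isolated)
Conditions: Pd(PPh3)4 (5 mol%), morpholine, THF, rt; citric acid wash; then pyridine/toluene, 100 °C
Reagents that add atoms: none
Why: Zerovalent palladium ionises both allyl esters and morpholine traps the allyl groups (Tsuji–Trost deallylation); malonic acid 20 then loses CO2 through a cyclic transition state that gives the acid enol and not a carbanion, so O1 should not be expelled and C2 is untouched, while C3 forms as an inconsequential mixture of epimers.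

Step 14
Reactants: 21 (2S,3RS)-2-[2,4-bis(tert-butyldimethylsilyloxy)phenyl]-8-[(E)-4-(tert-butyldimethylsilyloxy)-3-methylbut-2-enyl]-7-methoxychroman-3-carboxylic acid
Product: 23 (2S)-2-[2,4-bis(tert-butyldimethylsilyloxy)phenyl]-8-[(E)-4-(tert-butyldimethylsilyloxy)-3-methylbut-2-enyl]-7-methoxychroman, via Barton ester 22 (not isolated)
Conditions: N-hydroxypyridine-2-thione, DCC, DMAP (cat.), CH2Cl2, 0 °C, dark; then Bu3SnH, hν (tungsten lamp), toluene, rt
Reagents that add atoms: none
Why: Barton reductive decarboxylation; the thiohydroxamate ester fragments in a radical chain to CO2 and a C3 radical that takes hydrogen from Bu3SnH, so both C3 epimers converge on the methylene group and C2 takes no part.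

Step 15
Reactants: 23 (2S)-2-[2,4-bis(tert-butyldimethylsilyloxy)phenyl]-8-[(E)-4-(tert-butyldimethylsilyloxy)-3-methylbut-2-enyl]-7-methoxychroman
Product: 24 morusyunnansin E, 4-[(2S)-8-[(E)-4-hydroxy-3-methylbut-2-enyl]-7-methoxychroman-2-yl]benzene-1,3-diol
Conditions: TBAF, AcOH, THF, 0 °C
Reagents that add atoms: none
Why: Fluoride cleaves the two aryl silyl ethers and the primary silyl ether; acetic acid buffers the phenoxides so that ring C should not open through a quinone methide and C2 should stay (S).

## Compound list

1 | prenyl acetate (3-methylbut-2-enyl acetate) | CC(C)=CCOC(C)=O | starting material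
2 | (E)-4-acetoxy-2-methylbut-2-enal | CC(=O)OC/C=C(\C)C=O | intermediate (not isolated)
3 | (E)-4-hydroxy-3-methylbut-2-enyl acetate | CC(=O)OC/C=C(\C)CO | intermediate
4 | (E)-4-(tert-butyldimethylsilyloxy)-3-methylbut-2-enyl acetate | CC(=O)OC/C=C(\C)CO[Si](C)(C)C(C)(C)C | intermediate
5 | (E)-4-(tert-butyldimethylsilyloxy)-3-methylbut-2-en-1-ol | OC/C=C(\C)CO[Si](C)(C)C(C)(C)C | intermediate
6 | tert-butyl{[(E)-4-bromo-2-methylbut-2-enyl]oxy}dimethylsilane | BrC/C=C(\C)CO[Si](C)(C)C(C)(C)C | intermediate
7 | 1,3-dimethoxybenzene | COc1cccc(OC)c1 | starting material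
8 | 2,6-dimethoxyphenyllithium | [Li]c1c(OC)cccc1OC | intermediate (not isolated)
9 | 2-[(E)-4-(tert-butyldimethylsilyloxy)-3-methylbut-2-enyl]-1,3-dimethoxybenzene | COc1cccc(OC)c1C/C=C(\C)CO[Si](C)(C)C(C)(C)C | intermediate
10 | 2-[(E)-4-(tert-butyldimethylsilyloxy)-3-methylbut-2-enyl]-3-methoxyphenol | COc1cccc(O)c1C/C=C(\C)CO[Si](C)(C)C(C)(C)C | intermediate
11 | 6-[(E)-4-(tert-butyldimethylsilyloxy)-3-methylbut-2-enyl]-2-(hydroxymethyl)-5-methoxyphenol (salicyl alcohol, present as its magnesium alkoxide) | COc1ccc(CO)c(O)c1C/C=C(\C)CO[Si](C)(C)C(C)(C)C | intermediate (not isolated)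
12 | 3-[(E)-4-(tert-butyldimethylsilyloxy)-3-methylbut-2-enyl]-2-hydroxy-4-methoxybenzaldehyde | COc1ccc(C=O)c(O)c1C/C=C(\C)CO[Si](C)(C)C(C)(C)C | intermediate
13 | 2,4-dihydroxybenzaldehyde | O=Cc1ccc(O)cc1O | starting material
14 | 2,4-bis(tert-butyldimethylsilyloxy)benzaldehyde | O=Cc1ccc(O[Si](C)(C)C(C)(C)C)cc1O[Si](C)(C)C(C)(C)C | intermediate
15 | [2,4-bis(tert-butyldimethylsilyloxy)phenyl]methanol | OCc1ccc(O[Si](C)(C)C(C)(C)C)cc1O[Si](C)(C)C(C)(C)C | intermediate
16 | 2-{[2,4-bis(tert-butyldimethylsilyloxy)phenyl]methoxy}-3-[(E)-4-(tert-butyldimethylsilyloxy)-3-methylbut-2-enyl]-4-methoxybenzaldehyde | COc1ccc(C=O)c(OCc2ccc(O[Si](C)(C)C(C)(C)C)cc2O[Si](C)(C)C(C)(C)C)c1C/C=C(\C)CO[Si](C)(C)C(C)(C)C | intermediate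
17 | diallyl malonate | C=CCOC(=O)CC(=O)OCC=C | starting material
18 | diallyl 2-({2-{[2,4-bis(tert-butyldimethylsilyloxy)phenyl]methoxy}-3-[(E)-4-(tert-butyldimethylsilyloxy)-3-methylbut-2-enyl]-4-methoxyphenyl}methylidene)propanedioate | C=CCOC(=O)C(=Cc1ccc(OC)c(C/C=C(\C)CO[Si](C)(C)C(C)(C)C)c1OCc1ccc(O[Si](C)(C)C(C)(C)C)cc1O[Si](C)(C)C(C)(C)C)C(=O)OCC=C | intermediate (precursor of the key step)
19 | diallyl (2R)-2-[2,4-bis(tert-butyldimethylsilyloxy)phenyl]-8-[(E)-4-(tert-butyldimethylsilyloxy)-3-methylbut-2-enyl]-7-methoxychroman-3,3-dicarboxylate | COc1ccc2c(c1C/C=C(\C)CO[Si](C)(C)C(C)(C)C)O[C@H](c1ccc(O[Si](C)(C)C(C)(C)C)cc1O[Si](C)(C)C(C)(C)C)C(C(=O)OCC=C)(C(=O)OCC=C)C2 | intermediate (product of the key step)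
20 | (2R)-2-[2,4-bis(tert-butyldimethylsilyloxy)phenyl]-8-[(E)-4-(tert-butyldimethylsilyloxy)-3-methylbut-2-enyl]-7-methoxychroman-3,3-dicarboxylic acid | COc1ccc2c(c1C/C=C(\C)CO[Si](C)(C)C(C)(C)C)O[C@H](c1ccc(O[Si](C)(C)C(C)(C)C)cc1O[Si](C)(C)C(C)(C)C)C(C(=O)O)(C(=O)O)C2 | intermediate (not isolated)
21 | (2S,3RS)-2-[2,4-bis(tert-butyldimethylsilyloxy)phenyl]-8-[(E)-4-(tert-butyldimethylsilyloxy)-3-methylbut-2-enyl]-7-methoxychroman-3-carboxylic acid | COc1ccc2c(c1C/C=C(\C)CO[Si](C)(C)C(C)(C)C)O[C@H](c1ccc(O[Si](C)(C)C(C)(C)C)cc1O[Si](C)(C)C(C)(C)C)C(C(=O)O)C2 | intermediate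
22 | 2-thioxopyridin-1(2H)-yl (2S,3RS)-2-[2,4-bis(tert-butyldimethylsilyloxy)phenyl]-8-[(E)-4-(tert-butyldimethylsilyloxy)-3-methylbut-2-enyl]-7-methoxychroman-3-carboxylate (Barton ester) | COc1ccc2c(c1C/C=C(\C)CO[Si](C)(C)C(C)(C)C)O[C@H](c1ccc(O[Si](C)(C)C(C)(C)C)cc1O[Si](C)(C)C(C)(C)C)C(C(=O)ON1C=CC=CC1=S)C2 | intermediate (not isolated)
23 | (2S)-2-[2,4-bis(tert-butyldimethylsilyloxy)phenyl]-8-[(E)-4-(tert-butyldimethylsilyloxy)-3-methylbut-2-enyl]-7-methoxychroman | COc1ccc2c(c1C/C=C(\C)CO[Si](C)(C)C(C)(C)C)O[C@H](c1ccc(O[Si](C)(C)C(C)(C)C)cc1O[Si](C)(C)C(C)(C)C)CC2 | intermediate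
24 | morusyunnansin E, 4-[(2S)-8-[(E)-4-hydroxy-3-methylbut-2-enyl]-7-methoxychroman-2-yl]benzene-1,3-diol | COc1ccc2c(c1C/C=C(\C)CO)O[C@H](c1ccc(O)cc1O)CC2 | target

## Step count and uncertain steps

Total step count: 15. Longest linear sequence: 13 steps (steps 1 to 7 and 10 to 15); steps 8 and 9 form the side branch.

**Step 12 (key step, new method).**
- What may go wrong: the acceptor may not be activated enough, because ring A donates into it and the ligand tempers the Lewis acid. The Lewis acid may heterolyse the benzylic C–O bond of the ether in competition with hydride transfer. Facial selectivity may be poor, or the enantiomeric purity may erode if C2–C3 or C2–O1 of the product reopens through the same stabilised cation.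
- Fallback: starting from 18, achiral Sc(OTf)3 in ClCH2CH2Cl, the established racemic form of this hydride shift and cyclisation, should give racemic diallyl 2-[2,4-bis(tert-butyldimethylsilyloxy)phenyl]-8-[(E)-4-(tert-butyldimethylsilyloxy)-3-methylbut-2-enyl]-7-methoxychroman-3,3-dicarboxylate F1. Preparative chromatography on a chiral stationary phase would separate 19 from its (2S)-enantiomer F2, which is set aside. The route is rejoined at 19.

**Step 6.**
- What may go wrong: loss of the silyl ether at 120 °C, or incomplete demethylation.
- Fallback: starting from bromide 6 and commercially available 3-methoxyphenol F3. MOMCl and i-Pr2NEt in CH2Cl2 should give 1-methoxy-3-(methoxymethoxy)benzene F4. n-BuLi in THF at 0 °C lithiates between the two oxygens to [2-methoxy-6-(methoxymethoxy)phenyl]lithium F5. Alkylation with 6 gives tert-butyl{[(E)-4-[2-methoxy-6-(methoxymethoxy)phenyl]-2-methylbut-2-enyl]oxy}dimethylsilane F6. TMSOTf and 2,2'-bipyridyl in CH2Cl2 at 0 °C, then water, remove the aryl methoxymethyl group under buffered conditions that should spare the silyl ether. The route is rejoined at 10.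

**Step 10.**
- What may go wrong: ionisation of the activated, electron-rich benzylic oxyphosphonium species with self-alkylation, or sluggish attack by the hindered, chelated phenol.
- Fallback: starting from 15, CBr4 and PPh3 in CH2Cl2 at 0 °C give 1-(bromomethyl)-2,4-bis(tert-butyldimethylsilyloxy)benzene F7. It is used at once to alkylate phenol 12 with Ag2O in toluene at rt, a halide displacement that generates no free phenoxide in a polar solvent. The route is rejoined at 16.

**Step 14.**
- What may go wrong: rearrangement of the C3 radical before hydrogen transfer, by 1,2-shift of the ring B aryl group from C2 or by beta-scission of the C2–O1 bond.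
- Fallback: a non-radical excision starting from 21. Activation with isobutyl chloroformate and N-methylmorpholine in THF at −15 °C and reduction with NaBH4 give [(2S,3RS)-2-[2,4-bis(tert-butyldimethylsilyloxy)phenyl]-8-[(E)-4-(tert-butyldimethylsilyloxy)-3-methylbut-2-enyl]-7-methoxychroman-3-yl]methanol F8. Dess–Martin periodinane in CH2Cl2 gives the corresponding chroman-3-carbaldehyde F9. Stoichiometric RhCl(PPh3)3 in toluene at 110 °C removes the formyl group (Tsuji–Wilkinson decarbonylation). The route is rejoined at 23.

**Step 15.**
- What may go wrong: racemisation at C2 by reversible opening of ring C to a quinone methide once ring B phenoxides are present, or by acid ionisation of C2–O1.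
- Fallback: a staged deprotection starting from 23. KHF2 in MeOH at rt cleaves only the aryl silyl ethers, without free phenoxide, and gives 4-[(2S)-8-[(E)-4-(tert-butyldimethylsilyloxy)-3-methylbut-2-enyl]-7-methoxychroman-2-yl]benzene-1,3-diol F10. PPTS in MeOH at rt then frees the primary alcohol. The route is rejoined at 24.

## Further compounds

F1 | step 12 | racemic diallyl 2-[2,4-bis(tert-butyldimethylsilyloxy)phenyl]-8-[(E)-4-(tert-butyldimethylsilyloxy)-3-methylbut-2-enyl]-7-methoxychroman-3,3-dicarboxylate | COc1ccc2c(c1C/C=C(\C)CO[Si](C)(C)C(C)(C)C)OC(c1ccc(O[Si](C)(C)C(C)(C)C)cc1O[Si](C)(C)C(C)(C)C)C(C(=O)OCC=C)(C(=O)OCC=C)C2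
F2 | step 12 | diallyl (2S)-2-[2,4-bis(tert-butyldimethylsilyloxy)phenyl]-8-[(E)-4-(tert-butyldimethylsilyloxy)-3-methylbut-2-enyl]-7-methoxychroman-3,3-dicarboxylate (enantiomer of 19) | COc1ccc2c(c1C/C=C(\C)CO[Si](C)(C)C(C)(C)C)O[C@@H](c1ccc(O[Si](C)(C)C(C)(C)C)cc1O[Si](C)(C)C(C)(C)C)C(C(=O)OCC=C)(C(=O)OCC=C)C2
F3 | step 6 | 3-methoxyphenol | COc1cccc(O)c1
F4 | step 6 | 1-methoxy-3-(methoxymethoxy)benzene | COCOc1cccc(OC)c1
F5 | step 6 | [2-methoxy-6-(methoxymethoxy)phenyl]lithium | [Li]c1c(OC)cccc1OCOC
F6 | step 6 | tert-butyl{[(E)-4-[2-methoxy-6-(methoxymethoxy)phenyl]-2-methylbut-2-enyl]oxy}dimethylsilane | COCOc1cccc(OC)c1C/C=C(\C)CO[Si](C)(C)C(C)(C)C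
F7 | step 10 | 1-(bromomethyl)-2,4-bis(tert-butyldimethylsilyloxy)benzene | BrCc1ccc(O[Si](C)(C)C(C)(C)C)cc1O[Si](C)(C)C(C)(C)C
F8 | step 14 | [(2S,3RS)-2-[2,4-bis(tert-butyldimethylsilyloxy)phenyl]-8-[(E)-4-(tert-butyldimethylsilyloxy)-3-methylbut-2-enyl]-7-methoxychroman-3-yl]methanol | COc1ccc2c(c1C/C=C(\C)CO[Si](C)(C)C(C)(C)C)O[C@H](c1ccc(O[Si](C)(C)C(C)(C)C)cc1O[Si](C)(C)C(C)(C)C)C(CO)C2
F9 | step 14 | (2S,3RS)-2-[2,4-bis(tert-butyldimethylsilyloxy)phenyl]-8-[(E)-4-(tert-butyldimethylsilyloxy)-3-methylbut-2-enyl]-7-methoxychroman-3-carbaldehyde | COc1ccc2c(c1C/C=C(\C)CO[Si](C)(C)C(C)(C)C)O[C@H](c1ccc(O[Si](C)(C)C(C)(C)C)cc1O[Si](C)(C)C(C)(C)C)C(C=O)C2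
F10 | step 15 | 4-[(2S)-8-[(E)-4-(tert-butyldimethylsilyloxy)-3-methylbut-2-enyl]-7-methoxychroman-2-yl]benzene-1,3-diol | COc1ccc2c(c1C/C=C(\C)CO[Si](C)(C)C(C)(C)C)O[C@H](c1ccc(O)cc1O)CC2
A1 | alternative 1 | (R,E)-7-[2,4-bis(tert-butyldimethylsilyloxy)phenyl]-1-diazo-7-(triethylsilyloxy)hept-3-en-2-one | [N-]=[N+]=CC(=O)/C=C/CC[C@@H](O[Si](CC)(CC)CC)c1ccc(O[Si](C)(C)C(C)(C)C)cc1O[Si](C)(C)C(C)(C)C
A2 | alternative 1 | tert-butyl{[(E)-6-methoxy-2-methylhex-2-en-5-ynyl]oxy}dimethylsilane | COC#CC/C=C(\C)CO[Si](C)(C)C(C)(C)C
A3 | alternative 1 | 6-[(R)-3-[2,4-bis(tert-butyldimethylsilyloxy)phenyl]-3-(triethylsilyloxy)propyl]-2-[(E)-4-(tert-butyldimethylsilyloxy)-3-methylbut-2-enyl]-3-methoxyphenol | COc1ccc(CC[C@@H](O[Si](CC)(CC)CC)c2ccc(O[Si](C)(C)C(C)(C)C)cc2O[Si](C)(C)C(C)(C)C)c(O)c1C/C=C(\C)CO[Si](C)(C)C(C)(C)C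
A4 | alternative 2 | 2-[(E)-4-(tert-butyldimethylsilyloxy)-3-methylbut-2-enyl]-1-methoxy-3-(trimethylsilyloxy)-4-[1-(trimethylsilyloxy)ethenyl]cyclohexa-1,3-diene | COC1=C(C/C=C(\C)CO[Si](C)(C)C(C)(C)C)C(O[Si](C)(C)C)=C(CC1)C(=C)O[Si](C)(C)C
A5 | alternative 2 | (S)-2-[2,4-bis(tert-butyldimethylsilyloxy)phenyl]-8-[(E)-4-(tert-butyldimethylsilyloxy)-3-methylbut-2-enyl]-7-methoxy-2,3,5,6-tetrahydro-4H-chromen-4-one | COC1=C(C/C=C(\C)CO[Si](C)(C)C(C)(C)C)C2=C(CC1)C(=O)C[C@@H](c1ccc(O[Si](C)(C)C(C)(C)C)cc1O[Si](C)(C)C(C)(C)C)O2
A6 | alternative 3 | 6-[(E)-4-(tert-butyldimethylsilyloxy)-3-methylbut-2-enyl]-2-(hydroxymethyl)-5-methoxyphenol (same substance as 11) | COc1ccc(CO)c(O)c1C/C=C(\C)CO[Si](C)(C)C(C)(C)C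
A7 | alternative 3 | 2,4-bis(tert-butyldimethylsilyloxy)-1-ethenylbenzene | C=Cc1ccc(O[Si](C)(C)C(C)(C)C)cc1O[Si](C)(C)C(C)(C)C
A8 | alternative 3 | (2S)-2-[2,4-bis(tert-butyldimethylsilyloxy)phenyl]-8-[(E)-4-(tert-butyldimethylsilyloxy)-3-methylbut-2-enyl]-7-methoxychroman (same substance as 23) | COc1ccc2c(c1C/C=C(\C)CO[Si](C)(C)C(C)(C)C)O[C@H](c1ccc(O[Si](C)(C)C(C)(C)C)cc1O[Si](C)(C)C(C)(C)C)CC2
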